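**Retrosynthetic overview**

1. Target 27 is (13S)-15-formyloxylabd-8(17)-en-19-oic acid. The formate, the C19 acid (from an axial C19 aldehyde), the C8 methylene (Wittig) and the C4 quaternary centre (α-face methylation of a C4 aldehyde enolate) are late events on a trans-decalin.
2. The strategy rests on C10 (quaternary, bearing C20) and C5 being adjacent ring-fusion carbons flanked by C1 and C4. This unit maps onto the methyl-bearing C=C and the two carbonyls of 2-methoxy-5-methyl-1,4-benzoquinone, while C6–C9 of ring B, with oxygen at C8 and the side chain at C9, is a 1-alkyl-2-silyloxydiene.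
3. Key disconnection: C5–C6 and C9–C10 by an enantioselective quinone Diels–Alder reaction. Ring A arrives preformed as the quinone; ring B is the only ring closed, in that step.
4. The diene (C6–C9, C11–C16) comes from methyl hydrogen (R)-3-methylglutarate (source of C13), a Horner–Wadsworth–Emmons two-carbon extension and vinylmagnesium bromide.
5. After the cycloaddition, C5 is epimerised to the trans fusion, C4 is homologated by one carbon, ring A is stripped of oxygen (SmI2, then Barton–McCombie at C1), and C9 is epimerised once the C8 ketone is unmasked.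

Key step: step 8

Assumption: the binaphtholate ligand is taken as the enantiomer that leads to the 10R series; the sense of induction has to be read from the first adduct.
Numbering: labdane numbering is used for all ring compounds (C17 = methylene carbon on C8, C19 = carboxyl carbon on C4, C20 = methyl on C10, C11–C16 = side chain, oxygen on C15).

**Route**

Step 1
Reactants: 1 methyl hydrogen (R)-3-methylglutarate
Product: 2 methyl (R)-5-hydroxy-3-methylpentanoate
Conditions: BH3·SMe2, THF, 0 °C → rt; MeOH quench
Reagents that add atoms: none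
Why: Chemoselective borane reduction: the free acid is reduced through its acyloxyborane much faster than the methyl ester, and the C13 stereocentre is not touched.

Step 2
Reactants: 2 methyl (R)-5-hydroxy-3-methylpentanoate
Product: 3 methyl (R)-5-(tert-butyldiphenylsilyloxy)-3-methylpentanoate
Conditions: TBDPSCl, imidazole, CH2Cl2, 0 °C → rt
Reagents that add atoms: tert-butyl(chloro)diphenylsilane, CC(C)(C)[Si](Cl)(c1ccccc1)c1ccccc1
Why: Imidazole-mediated silyl ether formation protects the future C15 oxygen and prevents lactonisation of the hydroxy ester.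

Step 3
Reactants: 3 methyl (R)-5-(tert-butyldiphenylsilyloxy)-3-methylpentanoate
Product: 4 (R)-5-(tert-butyldiphenylsilyloxy)-3-methylpentanal
Conditions: i-Bu2AlH (1.05 equiv), CH2Cl2, −78 °C
Reagents that add atoms: none
Why: Partial ester reduction with i-Bu2AlH stops at the aluminium hemiacetal at −78 °C, which releases the aldehyde on work-up.

Step 4
Reactants: 4 (R)-5-(tert-butyldiphenylsilyloxy)-3-methylpentanal
Product: 5 (2E,5S)-7-(tert-butyldiphenylsilyloxy)-N-methoxy-N,5-dimethylhept-2-enamide
Conditions: (EtO)2P(O)CH2C(O)N(OMe)Me, NaH, THF, 0 °C → rt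
Reagents that add atoms: diethyl [2-[methoxy(methyl)amino]-2-oxoethyl]phosphonate, CCOP(=O)(OCC)CC(=O)N(C)OC
Why: Horner–Wadsworth–Emmons olefination adds C9 and C8 already at the Weinreb amide oxidation level; the alkene geometry is irrelevant because it is hydrogenated next.

Step 5
Reactants: 5 (2E,5S)-7-(tert-butyldiphenylsilyloxy)-N-methoxy-N,5-dimethylhept-2-enamide
Product: 6 (5S)-7-(tert-butyldiphenylsilyloxy)-N-methoxy-N,5-dimethylheptanamide
Conditions: H2 (1 atm), Pd/C, EtOAc, rt
Reagents that add atoms: none
Why: Heterogeneous hydrogenation saturates the conjugated alkene without cleaving the N–O bond or the silyl ether.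

Step 6
Reactants: 6 (5S)-7-(tert-butyldiphenylsilyloxy)-N-methoxy-N,5-dimethylheptanamide; 7 vinylmagnesium bromide
Product: 8 (7S)-9-(tert-butyldiphenylsilyloxy)-7-methylnon-1-en-3-one
Conditions: CH2=CHMgBr, THF, 0 °C; inverse quench into cold 1 M HCl
Reagents that add atoms: none
Why: Weinreb ketone synthesis: the chelated tetrahedral adduct prevents over-addition, and the cold acidic inverse quench keeps the liberated amine from adding to the vinyl ketone.

Step 7
Reactants: 8 (7S)-9-(tert-butyldiphenylsilyloxy)-7-methylnon-1-en-3-one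
Product: 9 (3Z,7S)-3-(tert-butyldimethylsilyloxy)-9-(tert-butyldiphenylsilyloxy)-7-methylnona-1,3-diene
Conditions: TBSOTf, Et3N, Et2O, −78 → 0 °C
Reagents that add atoms: tert-butyldimethylsilyl trifluoromethanesulfonate, CC(C)(C)[Si](C)(C)OS(=O)(=O)C(F)(F)F
Why: Soft enolisation (silyl enol ether formation) can only occur at the sp3 α-carbon C9 and should give the Z dienol ether, in which the chain is trans to the vinyl group and so avoids allylic strain.

Step 8
Reactants: 9 (3Z,7S)-3-(tert-butyldimethylsilyloxy)-9-(tert-butyldiphenylsilyloxy)-7-methylnona-1,3-diene; 10 2-methoxy-5-methyl-1,4-benzoquinone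
Product: 11 cis-fused adduct, (13S)-8-(tert-butyldimethylsilyloxy)-15-(tert-butyldiphenylsilyloxy)-3-methoxy-17,18,19-trinorlabda-2,7-diene-1,4-dione with 10β-methyl, 5β-H and 9β-H (C11 α, anti to C20)
Conditions: TiCl2[1,1'-bi-2-naphtholate] (20 mol %, tetravalent titanium; from TiCl2(Oi-Pr)2 and the binaphthol enantiomer that gives the 10R adduct, 4 Å sieves), CH2Cl2, −40 → −20 °C
Reagents that add atoms: none
Why: Tetravalent titanium chelated between the C4 carbonyl and the neighbouring methoxy oxygen lowers the LUMO of the C5=C10 alkene and makes C10 its electrophilic end, which pairs with C9, the nucleophilic terminus of the silyloxydiene, in an asynchronous concerted endo [4+2] cycloaddition. The closest known reaction types are chiral titanium binaphtholate-catalysed Diels–Alder reactions of quinones and the chelation-controlled cycloadditions of this quinone at its methyl-bearing alkene. Ring B is closed by intermolecular [4+2] annulation that forms C9–C10 and C5–C6 suprafacially on both partners. C10 is set by the ligand, which should shield one face of the chelated quinone; C5–H is cis to C20 because the dienophile geometry is retained, and C11 is anti to C20 because the Z-diene substituent is outside in the endo transition state, so C5 and C9 are kinetic and are corrected in steps 9 and 15. The step needs site selectivity (the methoxy-bearing alkene is a deactivated vinylogous ester), regioselectivity (chelation and the 2-silyloxy polarisation act in the same sense as the thermal reaction) and enantiofacial selectivity (ligand). The remote C13 centre exerts no control and only makes the minor facial product a diastereomer.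

Step 9
Reactants: 11 cis-fused adduct
Product: 12 trans-fused ene-dione, as 11 but with 5α-H (9β-H retained)
Conditions: DBU (0.3 equiv), toluene, rt
Reagents that add atoms: none
Why: Base-mediated cis-to-trans epimerisation of a quinone adduct: C5–H is the only enolisable hydrogen of the ene-dione, and equilibration through the C4 dienolate should favour the trans fusion, in which C20 and the C9 chain are trans-diaxial and the chain avoids allylic strain with the C8 silyloxy group; the silyl enol ether is inert to amine base.

Step 10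
Reactants: 12 trans-fused ene-dione
Product: 14 trans-fused 17,18,19-trinorlabd-7-ene-1,4-dione (8-OTBS; 15-OTBDPS; 5α-H; 9β-H), via 3-methoxy-1,4-dione 13 (not isolated)
Conditions: SmI2 (5 equiv, divalent samarium), THF–MeOH, −78 → 0 °C
Reagents that add atoms: none
Why: Single-electron reduction of the ene-dione gives the 3-methoxy-1,4-dione, whose C3–OMe bond α to the C4 ketone is then cleaved through the ketyl (SmI2 reduction of α-alkoxy ketones); silyl enol ether, silyl ether and C5 are not affected at low temperature.

Step 11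
Reactants: 14 trans-fused 1,4-dione
Product: 15 (13S)-8-(tert-butyldimethylsilyloxy)-15-(tert-butyldiphenylsilyloxy)-19-methoxy-17,18-dinorlabda-4(19),7-dien-1-one (5α-H, 9β-H; E/Z mixture at C4=C19)
Conditions: Ph3P(CH2OMe)Cl, KN(SiMe3)2, THF, 0 °C → rt
Reagents that add atoms: (methoxymethyl)triphenylphosphonium chloride, COC[P+](c1ccccc1)(c1ccccc1)c1ccccc1.[Cl-]
Why: Wittig methoxymethylenation should occur at the C4 ketone because the C1 ketone is neopentyl (next to quaternary C10); it installs C19 as an enol ether and at the same time removes the enolisable position next to C5, locking the trans fusion.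

Step 12
Reactants: 15 C4 methoxymethylene C1 ketone
Product: 16 corresponding C1 alcohol (C1 epimers, inconsequential)
Conditions: LiAlH4, THF, 0 °C
Reagents that add atoms: none
Why: Hydride reduction of the only remaining ketone; both enol ethers and the silyl ether are inert to LiAlH4 at 0 °C.

Step 13
Reactants: 16 C1 alcohol
Product: 18 O-(C1) S-methyl dithiocarbonate of alcohol 16, via sodium xanthate 17 (not isolated)
Conditions: NaH, imidazole (cat.), CS2, THF, 0 °C → rt; then MeI
Reagents that add atoms: carbon disulfide, S=C=S; iodomethane, CI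
Why: Xanthate formation (alkoxide addition to CS2, then S-methylation) prepares the hindered secondary alcohol for radical deoxygenation under conditions that tolerate the silyl enol ether.

Step 14
Reactants: 18 C1 xanthate
Product: 19 (13S)-8-(tert-butyldimethylsilyloxy)-15-(tert-butyldiphenylsilyloxy)-19-methoxy-17,18-dinorlabda-4(19),7-diene (5α-H, 9β-H; E/Z mixture)
Conditions: Bu3SnH, AIBN (cat.), toluene, 110 °C
Reagents that add atoms: none
Why: Barton–McCombie deoxygenation removes the C1 oxygen through a secondary radical, avoiding cationic intermediates next to quaternary C10 and leaving both enol ethers intact.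

Step 15
Reactants: 19 bis-enol ether
Product: 21 9α-H C8 ketone (C11 β; equatorial), via 9-epi ketone 20 (not isolated)
Conditions: TBAF, AcOH, THF, 0 °C; then NaOMe, MeOH, rt
Reagents that add atoms: none
Why: Buffered fluoride cleaves the silyl enol ether far faster than the primary tert-butyldiphenylsilyl ether, and methoxide then epimerises C9 through the C8 enolate to the equatorial side chain of the trans-decalin (thermodynamic α-epimerisation); the methyl enol ether is stable to both reagents.

Step 16
Reactants: 21 C8 ketone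
Product: 22 (13S)-15-(tert-butyldiphenylsilyloxy)-19-methoxy-18-norlabda-4(19),8(17)-diene (E/Z mixture)
Conditions: Ph3PCH3Br, KOt-Bu, toluene, rt → 80 °C
Reagents that add atoms: methyltriphenylphosphonium bromide, C[P+](c1ccccc1)(c1ccccc1)c1ccccc1.[Br-]
Why: Wittig methylenation of the hindered C8 ketone installs C17; enolisation under the basic conditions can only return the thermodynamic C9 configuration.

Step 17
Reactants: 22 diene enol ether
Product: 23 (13S)-15-(tert-butyldiphenylsilyloxy)-18-norlabd-8(17)-en-19-al (C4 epimers)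
Conditions: 1 M aq. HCl, THF, 0 °C → rt
Reagents that add atoms: water, O
Why: Enol ether hydrolysis by C-protonation and hemiacetal collapse is much faster than protonation of the 1,1-disubstituted alkene in dilute aqueous acid; the C4 epimers converge in the next step.

Step 18
Reactants: 23 C4 aldehyde (epimers)
Product: 24 (13S)-15-(tert-butyldiphenylsilyloxy)labd-8(17)-en-19-al (4α-methyl, 4β-formyl; 4S)
Conditions: KOt-Bu, MeI, THF/t-BuOH, 0 °C → rt
Reagents that add atoms: iodomethane, CI
Why: Aldehyde enolate alkylation: the planar potassium enolate should be C-methylated from the equatorial α face because the β face is blocked by the 1,3-diaxial C20 methyl, which sets C4 with the formyl group axial as in the target.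

Step 19
Reactants: 24 quaternary aldehyde
Product: 25 (13S)-15-hydroxylabd-8(17)-en-19-al
Conditions: TBAF, THF, rt
Reagents that add atoms: none
Why: Fluoride-mediated desilylation; the non-enolisable aldehyde and the alkene are inert.

Step 20
Reactants: 25 hydroxy aldehyde
Product: 26 (13S)-15-formyloxylabd-8(17)-en-19-al
Conditions: HCO2H/Ac2O (premixed), pyridine, CH2Cl2, 0 °C
Reagents that add atoms: acetic formic anhydride, CC(=O)OC=O (formed in the flask from formic acid, O=CO, and acetic anhydride, CC(=O)OC(C)=O)
Why: O-Formylation: the mixed anhydride transfers its formyl group selectively to the primary alcohol, and the hindered neopentyl aldehyde does not react.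

Step 21
Reactants: 26 formate aldehyde
Product: 27 (4S,5R,9S,10R,13S)-15-formyloxylabd-8(17)-en-19-oic acid (target)
Conditions: NaClO2, NaH2PO4, 2-methyl-2-butene, t-BuOH/H2O, 0 °C → rt
Reagents that add atoms: sodium chlorite, [Na+].[O-]Cl=O
Why: Pinnick oxidation converts the hindered aldehyde to the acid in a mildly acidic buffer that leaves the formate intact, with 2-methyl-2-butene scavenging hypochlorous acid to protect the exocyclic alkene.

**Compound list**

1 | methyl hydrogen (R)-3-methylglutarate | COC(=O)C[C@H](C)CC(=O)O | starting material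
2 | methyl (R)-5-hydroxy-3-methylpentanoate | COC(=O)C[C@H](C)CCO | intermediate
3 | methyl (R)-5-(tert-butyldiphenylsilyloxy)-3-methylpentanoate | COC(=O)C[C@H](C)CCO[Si](c1ccccc1)(c2ccccc2)C(C)(C)C | intermediate
4 | (R)-5-(tert-butyldiphenylsilyloxy)-3-methylpentanal | O=CC[C@H](C)CCO[Si](c1ccccc1)(c2ccccc2)C(C)(C)C | intermediate
5 | (2E,5S)-7-(tert-butyldiphenylsilyloxy)-N-methoxy-N,5-dimethylhept-2-enamide | CON(C)C(=O)/C=C/C[C@H](C)CCO[Si](c1ccccc1)(c2ccccc2)C(C)(C)C | intermediate
6 | (5S)-7-(tert-butyldiphenylsilyloxy)-N-methoxy-N,5-dimethylheptanamide | CON(C)C(=O)CCC[C@H](C)CCO[Si](c1ccccc1)(c2ccccc2)C(C)(C)C | intermediate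
7 | vinylmagnesium bromide | C=C[Mg]Br | starting material
8 | (7S)-9-(tert-butyldiphenylsilyloxy)-7-methylnon-1-en-3-one | C=CC(=O)CCC[C@H](C)CCO[Si](c1ccccc1)(c2ccccc2)C(C)(C)C | intermediate
9 | (3Z,7S)-3-(tert-butyldimethylsilyloxy)-9-(tert-butyldiphenylsilyloxy)-7-methylnona-1,3-diene | C=C/C(O[Si](C)(C)C(C)(C)C)=C/CC[C@H](C)CCO[Si](c1ccccc1)(c2ccccc2)C(C)(C)C | intermediate
10 | 2-methoxy-5-methyl-1,4-benzoquinone | COC1=CC(=O)C(C)=CC1=O | starting material
11 | cis-fused adduct: 8-OTBS, 15-OTBDPS, 3-methoxy-17,18,19-trinorlabda-2,7-diene-1,4-dione; 10β-Me, 5β-H, 9β-H, 13S | CC(C)(C)[Si](C)(C)OC1=CC[C@H]2[C@](C)(C(=O)C=C(OC)C2=O)[C@@H]1CC[C@H](C)CCO[Si](c3ccccc3)(c4ccccc4)C(C)(C)C | intermediate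
12 | trans-fused ene-dione: as 11 with 5α-H, 9β-H | CC(C)(C)[Si](C)(C)OC1=CC[C@@H]2[C@](C)(C(=O)C=C(OC)C2=O)[C@@H]1CC[C@H](C)CCO[Si](c3ccccc3)(c4ccccc4)C(C)(C)C | intermediate
13 | 3-methoxy-1,4-dione (C3 epimers), trans-fused, 9β-H; not isolated | CC(C)(C)[Si](C)(C)OC1=CC[C@@H]2[C@](C)(C(=O)CC(OC)C2=O)[C@@H]1CC[C@H](C)CCO[Si](c3ccccc3)(c4ccccc4)C(C)(C)C | intermediate
14 | trans-fused 8-OTBS, 15-OTBDPS 17,18,19-trinorlabd-7-ene-1,4-dione; 5α-H, 9β-H | CC(C)(C)[Si](C)(C)OC1=CC[C@@H]2[C@](C)(C(=O)CCC2=O)[C@@H]1CC[C@H](C)CCO[Si](c3ccccc3)(c4ccccc4)C(C)(C)C | intermediate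
15 | 8-OTBS, 15-OTBDPS, 19-methoxy-17,18-dinorlabda-4(19),7-dien-1-one; 5α-H, 9β-H, E/Z mixture | CC(C)(C)[Si](C)(C)OC1=CC[C@@H]2[C@](C)(C(=O)CCC2=COC)[C@@H]1CC[C@H](C)CCO[Si](c3ccccc3)(c4ccccc4)C(C)(C)C | intermediate
16 | C1 alcohol of 15 (C1 epimers, E/Z mixture) | CC(C)(C)[Si](C)(C)OC1=CC[C@@H]2[C@](C)(C(O)CCC2=COC)[C@@H]1CC[C@H](C)CCO[Si](c3ccccc3)(c4ccccc4)C(C)(C)C | intermediate
17 | sodium O-(C1) dithiocarbonate of 16; not isolated | CC(C)(C)[Si](C)(C)OC1=CC[C@@H]2[C@](C)(C(OC(=S)[S-])CCC2=COC)[C@@H]1CC[C@H](C)CCO[Si](c3ccccc3)(c4ccccc4)C(C)(C)C.[Na+] | intermediate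
18 | O-(C1) S-methyl dithiocarbonate of 16 | CC(C)(C)[Si](C)(C)OC1=CC[C@@H]2[C@](C)(C(OC(=S)SC)CCC2=COC)[C@@H]1CC[C@H](C)CCO[Si](c3ccccc3)(c4ccccc4)C(C)(C)C | intermediate
19 | 8-OTBS, 15-OTBDPS, 19-methoxy-17,18-dinorlabda-4(19),7-diene; 5α-H, 9β-H, E/Z mixture | CC(C)(C)[Si](C)(C)OC1=CC[C@@H]2[C@](C)(CCCC2=COC)[C@@H]1CC[C@H](C)CCO[Si](c3ccccc3)(c4ccccc4)C(C)(C)C | intermediate
20 | 9-epi C8 ketone (9β-H, C11 α), 15-OTBDPS, 19-methoxy-17,18-dinorlabd-4(19)-en-8-one; not isolated | O=C1CC[C@@H]2[C@](C)(CCCC2=COC)[C@@H]1CC[C@H](C)CCO[Si](c3ccccc3)(c4ccccc4)C(C)(C)C | intermediate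
21 | C8 ketone with natural C9 (9α-H, C11 β), 15-OTBDPS, 19-methoxy-17,18-dinorlabd-4(19)-en-8-one | O=C1CC[C@@H]2[C@](C)(CCCC2=COC)[C@H]1CC[C@H](C)CCO[Si](c3ccccc3)(c4ccccc4)C(C)(C)C | intermediate
22 | 15-OTBDPS, 19-methoxy-18-norlabda-4(19),8(17)-diene (E/Z mixture) | C=C1CC[C@@H]2[C@](C)(CCCC2=COC)[C@H]1CC[C@H](C)CCO[Si](c3ccccc3)(c4ccccc4)C(C)(C)C | intermediate
23 | 15-OTBDPS 18-norlabd-8(17)-en-19-al (C4 epimers) | C=C1CC[C@@H]2[C@](C)(CCCC2C=O)[C@H]1CC[C@H](C)CCO[Si](c3ccccc3)(c4ccccc4)C(C)(C)C | intermediate
24 | (4S,13S)-15-(tert-butyldiphenylsilyloxy)labd-8(17)-en-19-al | C=C1CC[C@@H]2[C@](C)(CCC[C@]2(C)C=O)[C@H]1CC[C@H](C)CCO[Si](c3ccccc3)(c4ccccc4)C(C)(C)C | intermediate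
25 | (13S)-15-hydroxylabd-8(17)-en-19-al | C=C1CC[C@@H]2[C@](C)(CCC[C@]2(C)C=O)[C@H]1CC[C@H](C)CCO | intermediate
26 | (13S)-15-formyloxylabd-8(17)-en-19-al | C=C1CC[C@@H]2[C@](C)(CCC[C@]2(C)C=O)[C@H]1CC[C@H](C)CCOC=O | intermediate
27 | (4S,5R,9S,10R,13S)-15-formyloxylabd-8(17)-en-19-oic acid | C=C1CC[C@@H]2[C@](C)(CCC[C@]2(C)C(=O)O)[C@H]1CC[C@H](C)CCOC=O | target

**Step count**

Total steps: 21. Longest linear sequence: 21 steps (1 → 27); quinone 10 and Grignard reagent 7 enter as purchased partners.

**Steps most likely to fail**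

Step 8 (key cycloaddition). Facial discrimination by the titanium catalyst may be low with this α-methoxy chelate, or the Lewis acid may desilylate the diene or divert it into a stepwise Mukaiyama–Michael addition. The fallback sets out from 9 and 10 and comes back at 11. The cycloaddition is run thermally without Lewis acid (toluene, 60–80 °C). The more electron-poor C4 carbonyl of the quinone should impose the same regiochemistry and the endo rule the same relative configuration, but both quinone faces then react. The product is 11 together with its ring-antipodal diastereomer, the 10α-methyl cis adduct F1. The two differ through the fixed 13S centre and are separated by preparative chromatography on a chiral stationary phase; 11 continues in step 9.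

Step 9 (ring-fusion epimerisation). The equilibrium may not lie far enough on the trans side because ring A is flattened and the C9 chain is still axial, so cis and trans isomers could be close in energy. The fallback sets out from 11 and comes back at 12, replacing thermodynamic by kinetic control. Compound 11 is deprotonated with KN(SiMe3)2 in THF at −78 °C to the potassium C4(5)-dienolate F2 (C5–H is the only acidic hydrogen). F2 is protonated at −78 °C with AcOH, which should deliver the proton to C5 from the α face opposite the angular C20 methyl and give 12.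

Step 11 (methoxymethylenation at C4). The basic ylide may enolise the C4 ketone instead of adding to it, which would stall the olefination and erode the C5 configuration, or it may fail to discriminate between C4 and C1. The fallback sets out from 14 and comes back at 15 by a Peterson olefination. [Methoxy(trimethylsilyl)methyl]lithium, generated from (methoxymethyl)trimethylsilane and sec-BuLi in THF at −78 °C, is a smaller and more nucleophilic carbanion and should add to the C4 ketone to give the β-hydroxysilane F3. KH in THF then eliminates trimethylsilanolate to give 15.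

Further compounds
F1 | step 8 | ring-antipodal cis adduct (10α-methyl, 5α-H, 9α-H, 13S) | CC(C)(C)[Si](C)(C)OC1=CC[C@@H]2[C@@](C)(C(=O)C=C(OC)C2=O)[C@H]1CC[C@H](C)CCO[Si](c3ccccc3)(c4ccccc4)C(C)(C)C
F2 | step 9 | potassium C4(5)-dienolate of 11 | CC(C)(C)[Si](C)(C)OC1=CCC2=C([O-])C(OC)=CC(=O)[C@]2(C)[C@@H]1CC[C@H](C)CCO[Si](c3ccccc3)(c4ccccc4)C(C)(C)C.[K+]
F3 | step 11 | C4 β-hydroxysilane, 4-hydroxy-4-[methoxy(trimethylsilyl)methyl] adduct of 14 | CC(C)(C)[Si](C)(C)OC1=CC[C@@H]2[C@](C)(C(=O)CCC2(O)C(OC)[Si](C)(C)C)[C@@H]1CC[C@H](C)CCO[Si](c3ccccc3)(c4ccccc4)C(C)(C)C
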